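**Retrosynthetic overview**

1. Target ⇐ removal of a tosyl group from the free phenol ⇐ exo-selective cationic closure of ring B (O-5–C-4) ⇐ diol ⇐ aryl Grignard reagent + lactol ⇐ cis-fused furofuranone (ring A complete, ring B still a γ-lactone).
2. Furofuranone ⇐ Krapcho removal of an angular ester ⇐ key step: formal (3+2) annulation of formaldehyde with a lactone-fused donor–acceptor cyclopropane, which closes ring A through the bonds C-3–C-3a and O-2–C-1 (target numbering).
3. Cyclopropane lactone ⇐ reduction/lactonisation ⇐ amine-catalysed cyclopropanation of O-tosylconiferaldehyde with dimethyl bromomalonate, the only catalytic stereo-event; C-6a comes from it directly, C-1 from it by inversion, C-3a and C-4 by relay.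
4. Enabling feature: in ring A (C-1, O-2, C-3, C-3a, C-6a) the aryl-bearing C-1 and the ring-fusion carbon C-3a are 1,3-related through C-6a, and C-3a is α to C-4, which can be carried as the lactone carbonyl of ring B. C-1/C-6a/C-3a is therefore a masked donor–acceptor cyclopropane and O-2–C-3 a formaldehyde unit. The guaiacyl group at C-1 is endo (cis to C-6), which is what inversion at the donor carbon of the trans cyclopropane gives.
5. Ring order: cyclopropane → γ-lactone (ring B at the acid oxidation level) → ring A (key step) → ring B reopened by the Grignard reagent and reclosed as the 2-aryl tetrahydrofuran.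

Key step: step 4

Remark: the SMILES is read as the (1S,3aS,4R,6aS) furofuran with the free-phenol aryl endo and the prenyloxyaryl exo (epipinoresinol type). The lactol and the diol are carried as mixtures at the lactol/carbinol carbon, which is reset in step 9. "Tosyloxy" means 4-methylbenzenesulfonyloxy and "prenyl" means 3-methylbut-2-en-1-yl.

**Route**

Step 1
Reactants: 1 (E)-coniferaldehyde [(E)-3-(4-hydroxy-3-methoxyphenyl)prop-2-enal]
Product: 2 (E)-2-methoxy-4-(3-oxoprop-1-en-1-yl)phenyl 4-methylbenzenesulfonate
Conditions: TsCl (1.1 equiv), Et3N (1.5 equiv), DMAP (5 mol%), CH2Cl2, 0 °C → rt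
Reagents that add atoms: p-toluenesulfonyl chloride, Cc1ccc(cc1)S(Cl)(=O)=O
Why: O-sulfonylation of the phenol, giving a group that survives all later steps and, by withdrawing electron density from the ring, later keeps the cyclopropane opening stereospecific and the benzylic ether at C-1 configurationally stable; no stereocentre is formed.

Step 2
Reactants: 2 (E)-2-methoxy-4-(3-oxoprop-1-en-1-yl)phenyl 4-methylbenzenesulfonate; 3 dimethyl bromomalonate
Product: 4 dimethyl (2R,3S)-3-formyl-2-[3-methoxy-4-(tosyloxy)phenyl]cyclopropane-1,1-dicarboxylate (aryl and formyl trans)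
Conditions: (R)-α,α-diphenylprolinol trimethylsilyl ether (20 mol%), 2,6-lutidine (1.1 equiv), CH2Cl2, 0 °C → rt
Reagents that add atoms: none
Why: Michael-initiated ring closure under iminium/enamine catalysis (organocatalytic cyclopropanation of an enal with a bromomalonate), in which the Ar2C(OSiMe3) group of the (R) catalyst should shield the Si face of C-β of the s-trans E-iminium ion so that the malonate adds to the Re face and sets the aryl-bearing carbon (R), after which the enamine displaces bromide in a 3-exo-tet closure that places the formyl group trans to the aryl group (S).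

Step 3
Reactants: 4 dimethyl (2R,3S)-3-formyl-2-[3-methoxy-4-(tosyloxy)phenyl]cyclopropane-1,1-dicarboxylate
Product: 6 methyl (1R,5S,6R)-6-[3-methoxy-4-(tosyloxy)phenyl]-2-oxo-3-oxabicyclo[3.1.0]hexane-1-carboxylate (aryl exo), via hydroxymethyl diester 5 (not isolated)
Conditions: NaBH4, MeOH, −10 °C; then p-TsOH (cat.), CH2Cl2, rt
Reagents that add atoms: none
Why: Chemoselective borohydride reduction of the aldehyde followed by acid-catalysed lactonisation of the primary alcohol onto the cis ester, which leaves both existing stereocentres untouched, makes C-1 stereogenic only because the cis ester alone can close, and leaves the aryl group exo.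

Step 4
Reactants: 6 methyl (1R,5S,6R)-6-[3-methoxy-4-(tosyloxy)phenyl]-2-oxo-3-oxabicyclo[3.1.0]hexane-1-carboxylate
Product: 7 methyl (3aS,4S,6aS)-4-[3-methoxy-4-(tosyloxy)phenyl]-1-oxotetrahydrofuro[3,4-c]furan-6a-carboxylate (cis-fused; aryl endo, cis to C-3)
Conditions: Sn(OTf)2 (10 mol%), (CH2O)n (5 equiv), 4 Å MS, ClCH2CH2Cl, 45 °C
Reagents that add atoms: formaldehyde (charged as paraformaldehyde), C=O
Why: Proposed new method: the Lewis acid should chelate the lactone and ester carbonyl groups on C-1 of 6 and polarise the C-1–C-6 bond into a tight benzylic ion pair, the oxygen atom of formaldehyde then attacks C-6 from the side opposite C-1, and the metal enolate adds to the resulting O-alkylated formaldehyde oxocarbenium ion, so that O-5–C-4 and C-6–C-6a of 7 (O-2–C-1 and C-3–C-3a of the target) form in one operation. The closest known reaction type is the Lewis acid-catalysed (3+2) annulation of aldehydes with 2-arylcyclopropane-1,1-dicarboxylates to tetrahydrofurans, established for aryl, alkenyl and alkyl aldehydes and known to run with inversion at the donor carbon; what has not been shown is formaldehyde (a weaker oxygen nucleophile, released from its polymer) as the partner, here with the acceptor pair tied into a fused lactone. Ring A closes in the C–C bond-forming event, a 5-(enolexo)-endo-trig aldol-type attack of the enolate carbon on the oxocarbenium carbon, the closure common to annulations of this type. C-4 is set by the stereospecific inversion, which turns the exo (trans) aryl group of 6 into the endo aryl group of 7, and the quaternary C-6a is dictated by C-3a because the new ring can only be cis-fused to the lactone. The step needs attack with inversion in place of a free benzylic cation, cleavage of C-1–C-6 and not C-1–C-5, and no hydroxymethylation of the arene: the tosyloxy group damps both the donor power of the aryl group and the nucleophilicity of its ring, ring-opening and reclosure can only return the same exo cyclopropane because C-5 is fixed and the lactone must stay cis-fused, and only C-6 carries a cation-stabilising substituent.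

Step 5
Reactants: 7 methyl (3aS,4S,6aS)-4-[3-methoxy-4-(tosyloxy)phenyl]-1-oxotetrahydrofuro[3,4-c]furan-6a-carboxylate
Product: 8 (3aS,4S,6aS)-4-[3-methoxy-4-(tosyloxy)phenyl]tetrahydro-1H,3H-furo[3,4-c]furan-1-one
Conditions: LiCl (3 equiv), H2O (2 equiv), DMSO, 140 °C
Reagents that add atoms: none
Why: Krapcho demethoxycarbonylation, in which chloride dealkylates the methyl ester, the carboxylate loses CO2 and the lactone enolate is protonated on the convex face to the only possible cis-fused bicycle, so that C-6a follows from C-3a, while the enolate cannot expel O-5 because that would be a retro-5-endo-trig elimination.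

Step 6
Reactants: 8 (3aS,4S,6aS)-4-[3-methoxy-4-(tosyloxy)phenyl]tetrahydro-1H,3H-furo[3,4-c]furan-1-one
Product: 9 (3aS,4S,6aS)-4-[3-methoxy-4-(tosyloxy)phenyl]tetrahydro-1H,3H-furo[3,4-c]furan-1-ol (mixture of anomers)
Conditions: DIBAL-H (1.1 equiv), CH2Cl2, −78 °C; Rochelle salt work-up
Reagents that add atoms: none
Why: Partial reduction of a γ-lactone to the lactol with diisobutylaluminium hydride, which should stop at the tetrahedral aluminium alkoxide at −78 °C, with the aryl sulfonate inert and the new lactol centre (anomeric mixture) of no consequence.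

Step 7
Reactants: 10 4-bromo-2-methoxyphenol
Product: 11 4-bromo-2-methoxy-1-[(3-methylbut-2-en-1-yl)oxy]benzene
Conditions: prenyl bromide (1.2 equiv), K2CO3, acetone, 55 °C
Reagents that add atoms: prenyl bromide (1-bromo-3-methylbut-2-ene), CC(C)=CCBr
Why: Williamson ether synthesis, the phenoxide displacing the primary allylic bromide by SN2 at oxygen, with no stereocentre involved.

Step 8
Reactants: 9 (3aS,4S,6aS)-4-[3-methoxy-4-(tosyloxy)phenyl]tetrahydro-1H,3H-furo[3,4-c]furan-1-ol; 11 4-bromo-2-methoxy-1-[(3-methylbut-2-en-1-yl)oxy]benzene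
Product: 13 4-[(2S,3S,4S)-4-{hydroxy[3-methoxy-4-(prenyloxy)phenyl]methyl}-3-(hydroxymethyl)oxolan-2-yl]-2-methoxyphenyl 4-methylbenzenesulfonate (both carbinol epimers), via arylmagnesium bromide 12 (not isolated)
Conditions: 11 (3 equiv), Mg, THF, 40 °C; then 9, THF, 0 °C → rt; aq. NH4Cl
Reagents that add atoms: none
Why: Grignard addition to the hydroxy aldehyde that is in equilibrium with the lactol (one equivalent of 12 is spent on the lactol O–H), giving the carbinol carbon as a mixture of epimers, which is acceptable because that centre is ionised in step 9, while C-2, C-3 and C-4 of the oxolane are untouched.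

Step 9
Reactants: 13 4-[(2S,3S,4S)-4-{hydroxy[3-methoxy-4-(prenyloxy)phenyl]methyl}-3-(hydroxymethyl)oxolan-2-yl]-2-methoxyphenyl 4-methylbenzenesulfonate
Product: 14 4-[(1S,3aS,4R,6aS)-4-{3-methoxy-4-[(3-methylbut-2-en-1-yl)oxy]phenyl}tetrahydro-1H,3H-furo[3,4-c]furan-1-yl]-2-methoxyphenyl 4-methylbenzenesulfonate
Conditions: CSA (10 mol%), 4 Å MS, CH2Cl2, 0 °C
Reagents that add atoms: none
Why: Acid-catalysed dehydrative etherification (SN1) in which either carbinol epimer ionises to the same 4-alkoxybenzylic cation and the primary hydroxyl traps it in a 5-exo-trig closure through the conformer with H-3a in the cation plane (minimal allylic 1,3-strain), which should place the aryl group cis to H-3a, that is exo (4R), while the tosyloxy-substituted benzylic ether at C-1 should not ionise and its ring is too electron-poor to capture the cation.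

Step 10
Reactants: 14 4-[(1S,3aS,4R,6aS)-4-{3-methoxy-4-[(3-methylbut-2-en-1-yl)oxy]phenyl}tetrahydro-1H,3H-furo[3,4-c]furan-1-yl]-2-methoxyphenyl 4-methylbenzenesulfonate
Product: 15 4-[(1S,3aS,4R,6aS)-4-{3-methoxy-4-[(3-methylbut-2-en-1-yl)oxy]phenyl}tetrahydro-1H,3H-furo[3,4-c]furan-1-yl]-2-methoxyphenol (target)
Conditions: KOH (5 equiv), 1,4-dioxane/H2O (3:1), 80 °C; then dilute HCl to pH 6
Reagents that add atoms: none
Why: Alkaline hydrolysis of the aryl sulfonate by attack of hydroxide at sulfur (S–O cleavage), which should free the phenol without touching the prenyl ether or the two benzylic ethers and without epimerising C-1, since that would need expulsion of an alkoxide from the phenoxide (quinone methide formation), which is not expected at this temperature.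

**Compound list**

1 | (E)-coniferaldehyde | COc1cc(/C=C/C=O)ccc1O | starting material
2 | (E)-2-methoxy-4-(3-oxoprop-1-en-1-yl)phenyl 4-methylbenzenesulfonate | COc1cc(/C=C/C=O)ccc1OS(=O)(=O)c1ccc(C)cc1 | intermediate
3 | dimethyl bromomalonate | COC(=O)C(Br)C(=O)OC | starting material
4 | dimethyl (2R,3S)-3-formyl-2-[3-methoxy-4-(tosyloxy)phenyl]cyclopropane-1,1-dicarboxylate | COc1cc([C@H]2[C@H](C=O)C2(C(=O)OC)C(=O)OC)ccc1OS(=O)(=O)c1ccc(C)cc1 | intermediate
5 | dimethyl (2R,3S)-3-(hydroxymethyl)-2-[3-methoxy-4-(tosyloxy)phenyl]cyclopropane-1,1-dicarboxylate | COc1cc([C@H]2[C@H](CO)C2(C(=O)OC)C(=O)OC)ccc1OS(=O)(=O)c1ccc(C)cc1 | intermediate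
6 | methyl (1R,5S,6R)-6-[3-methoxy-4-(tosyloxy)phenyl]-2-oxo-3-oxabicyclo[3.1.0]hexane-1-carboxylate | COc1cc([C@H]2[C@@H]3COC(=O)[C@@]32C(=O)OC)ccc1OS(=O)(=O)c1ccc(C)cc1 | intermediate
7 | methyl (3aS,4S,6aS)-4-[3-methoxy-4-(tosyloxy)phenyl]-1-oxotetrahydrofuro[3,4-c]furan-6a-carboxylate | COc1cc([C@H]2OC[C@]3(C(=O)OC)[C@H]2COC3=O)ccc1OS(=O)(=O)c1ccc(C)cc1 | intermediate
8 | (3aS,4S,6aS)-4-[3-methoxy-4-(tosyloxy)phenyl]tetrahydro-1H,3H-furo[3,4-c]furan-1-one | COc1cc([C@H]2OC[C@@H]3[C@H]2COC3=O)ccc1OS(=O)(=O)c1ccc(C)cc1 | intermediate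
9 | (3aS,4S,6aS)-4-[3-methoxy-4-(tosyloxy)phenyl]tetrahydro-1H,3H-furo[3,4-c]furan-1-ol (anomeric mixture, lactol carbon undefined) | COc1cc([C@H]2OC[C@@H]3[C@H]2COC3O)ccc1OS(=O)(=O)c1ccc(C)cc1 | intermediate
10 | 4-bromo-2-methoxyphenol | COc1cc(Br)ccc1O | starting material
11 | 4-bromo-2-methoxy-1-[(3-methylbut-2-en-1-yl)oxy]benzene | COc1cc(Br)ccc1OCC=C(C)C | intermediate
12 | {3-methoxy-4-[(3-methylbut-2-en-1-yl)oxy]phenyl}magnesium bromide | COc1cc([Mg]Br)ccc1OCC=C(C)C | intermediate
13 | 4-[(2S,3S,4S)-4-{hydroxy[3-methoxy-4-(prenyloxy)phenyl]methyl}-3-(hydroxymethyl)oxolan-2-yl]-2-methoxyphenyl 4-methylbenzenesulfonate (carbinol carbon undefined) | COc1cc([C@H]2OC[C@@H](C(O)c3ccc(OCC=C(C)C)c(OC)c3)[C@H]2CO)ccc1OS(=O)(=O)c1ccc(C)cc1 | intermediate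
14 | 4-[(1S,3aS,4R,6aS)-4-{3-methoxy-4-[(3-methylbut-2-en-1-yl)oxy]phenyl}tetrahydro-1H,3H-furo[3,4-c]furan-1-yl]-2-methoxyphenyl 4-methylbenzenesulfonate | COc1cc([C@H]2OC[C@@H]3[C@H]2CO[C@H]3c2ccc(OCC=C(C)C)c(OC)c2)ccc1OS(=O)(=O)c1ccc(C)cc1 | intermediate
15 | 4-[(1S,3aS,4R,6aS)-4-{3-methoxy-4-[(3-methylbut-2-en-1-yl)oxy]phenyl}tetrahydro-1H,3H-furo[3,4-c]furan-1-yl]-2-methoxyphenol | COc1cc([C@H]2OC[C@@H]3[C@H]2CO[C@H]3c2ccc(OCC=C(C)C)c(OC)c2)ccc1O | target

**Step count and risks**

Total steps: 10. Longest linear sequence: 9 (steps 1–6 and 8–10; step 7 is the side branch).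

Step 4 (key step). What may go wrong: the weakly nucleophilic formaldehyde, released slowly from its polymer, may capture the ion pair too slowly, so that hydrolytic ring-opening, ionisation to a free benzylic cation (loss of the inversion at C-4) or hydroxymethylation of the arene compete. Fallback with known chemistry: starting from 6, the same Lewis acid annulation is run with (E)-cinnamaldehyde, an aldehyde class for which it is established (Sn(OTf)2, CH2Cl2, rt; same inversion at C-4), to give the 6-styryl furofuranone ester F1. Ozonolysis (O3, CH2Cl2/MeOH, −78 °C; Me2S) cuts the styryl group to the 6-formyl furofuranone ester F2. Tsuji–Wilkinson decarbonylation with RhCl(PPh3)3 (1 equiv, toluene, 110 °C) then removes the formyl carbon and the sequence comes back to the route at 7.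

Step 9. What may go wrong: at the acidity needed to ionise the benzylic alcohol the prenyl ether may be protonated (loss of the prenyl group, chroman formation), and capture of the cation may be incompletely face-selective or be followed by re-ionisation and epimerisation at C-4. Fallback: the prenyl group is brought in last. Starting from 10, silylation (TBSCl, imidazole, DMF) gives the aryl silyl ether F3, whose Grignard reagent F4 (Mg, THF) adds to lactol 9 to give the silyloxyaryl diol F5. Ring B is closed on this prenyl-free substrate (CSA, CH2Cl2, 0 °C, or mesylation of the benzylic alcohol with MsCl/Et3N) to the silyl-protected furofuran F6. TBAF (THF, 0 °C) frees the furofuran phenol F7 while the tosylate on the other ring stays, and O-prenylation (prenyl bromide, K2CO3, acetone) returns to the route at 14.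

Step 5. What may go wrong: chloride may attack the lactone CH2 in place of the ester methyl group (ring-opened chloro acid), and the aryl sulfonate may be partly cleaved at 140 °C. Fallback: dealkylative decarboxylation is replaced by hydrolysis and decarboxylation of the free acid. Starting from 7, Me3SnOH (ClCH2CH2Cl, 80 °C) cleaves the methyl ester selectively to the malonic half-acid F8, which should lose CO2 on heating in toluene (100 °C) and rejoin the route at 8.

Further compounds
F1 | step 4 | methyl (3aS,4S,6aS)-4-[3-methoxy-4-(tosyloxy)phenyl]-1-oxo-6-[(E)-2-phenylethenyl]tetrahydrofuro[3,4-c]furan-6a-carboxylate (C-6 undefined, cis to the aryl expected, lost later) | COc1cc([C@H]2OC(/C=C/c3ccccc3)[C@]3(C(=O)OC)[C@H]2COC3=O)ccc1OS(=O)(=O)c1ccc(C)cc1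
F2 | step 4 | methyl (3aS,4S,6aS)-6-formyl-4-[3-methoxy-4-(tosyloxy)phenyl]-1-oxotetrahydrofuro[3,4-c]furan-6a-carboxylate (C-6 undefined) | COc1cc([C@H]2OC(C=O)[C@]3(C(=O)OC)[C@H]2COC3=O)ccc1OS(=O)(=O)c1ccc(C)cc1
F3 | step 9 | (4-bromo-2-methoxyphenoxy)(tert-butyl)dimethylsilane | COc1cc(Br)ccc1O[Si](C)(C)C(C)(C)C
F4 | step 9 | {4-[(tert-butyldimethylsilyl)oxy]-3-methoxyphenyl}magnesium bromide | COc1cc([Mg]Br)ccc1O[Si](C)(C)C(C)(C)C
F5 | step 9 | 4-[(2S,3S,4S)-4-{[4-(tert-butyldimethylsilyloxy)-3-methoxyphenyl](hydroxy)methyl}-3-(hydroxymethyl)oxolan-2-yl]-2-methoxyphenyl 4-methylbenzenesulfonate (carbinol carbon undefined) | COc1cc([C@H]2OC[C@@H](C(O)c3ccc(O[Si](C)(C)C(C)(C)C)c(OC)c3)[C@H]2CO)ccc1OS(=O)(=O)c1ccc(C)cc1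
F6 | step 9 | 4-[(1S,3aS,4R,6aS)-4-{4-[(tert-butyldimethylsilyl)oxy]-3-methoxyphenyl}tetrahydro-1H,3H-furo[3,4-c]furan-1-yl]-2-methoxyphenyl 4-methylbenzenesulfonate | COc1cc([C@H]2OC[C@@H]3[C@H]2CO[C@H]3c2ccc(O[Si](C)(C)C(C)(C)C)c(OC)c2)ccc1OS(=O)(=O)c1ccc(C)cc1
F7 | step 9 | 4-[(1S,3aS,4R,6aS)-4-(4-hydroxy-3-methoxyphenyl)tetrahydro-1H,3H-furo[3,4-c]furan-1-yl]-2-methoxyphenyl 4-methylbenzenesulfonate | COc1cc([C@H]2OC[C@@H]3[C@H]2CO[C@H]3c2ccc(O)c(OC)c2)ccc1OS(=O)(=O)c1ccc(C)cc1
F8 | step 5 | (3aS,4S,6aS)-4-[3-methoxy-4-(tosyloxy)phenyl]-1-oxotetrahydrofuro[3,4-c]furan-6a-carboxylic acid | COc1cc([C@H]2OC[C@]3(C(=O)O)[C@H]2COC3=O)ccc1OS(=O)(=O)c1ccc(C)cc1
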